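**Retrosynthetic overview**

Locants: ring A = C1 (C=CH2), C2, C3, C4 (CHBr), C5 (CMe2), C6 (spiro); ring B = C6, C7=C8, C9 (=C12HBr), C10, C11. Late changes only: C4–Br from C4–OH with inversion, C1=CH2 from C1=O, C7=C8 from a C8 carbinol.
Key disconnection, one operation: move C5 back from C6 to C1 (six-membered ring A → silyloxycyclopentane) and cut C7–C8 (ring B → alkene + aldehyde). This unravels the spiro hydroxy ketone to a monocyclic cyclopentanol silyl ether with a 1,1-disubstituted alkene and a Z-β-bromoenal.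
Enabling feature: spiro C6 sits in ring A between quaternary C5 and C1, a latent carbonyl (pinacol retron). In ring B it is one CH2/CH (C7) away from C8, the allylic carbon beside C9 (Prins retron). A cation at C6 can therefore be made by closing ring B and quenched by expanding ring A.
Precursor assembly: a yeast-desymmetrized C7 cyclopentanedione, a C4 alkenyl anion (C6, C7, C10, C11) and a C3 propargylic alcohol (C8, C9, C12). Anti-carbomagnesiation/bromination of the latter fixes the Z-bromoalkene before any ring of the target exists.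
Ring order: the cyclopentane is present from the start; ring B and the six-membered ring A form together in the key step; no ring is formed afterwards.

Key step: step 8

Remark on the chemistry: the carbinol carbon C8 created in step 8 is expected as a mixture of epimers. Both give the same diene in step 9, so this centre is left undefined in the SMILES of 15 and 16.

**Route**

Step 1
Reactants: 1 2,2-dimethylcyclopentane-1,3-dione
Product: 2 (S)-3-hydroxy-2,2-dimethylcyclopentan-1-one
Conditions: baker's yeast (Saccharomyces cerevisiae), sucrose, H2O, 30 °C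
Reagents that add atoms: none
Why: Enzymatic desymmetrizing reduction of one of the two homotopic carbonyl groups (yeast ketoreductase) should set the (S)-carbinol that later becomes the bromine-bearing carbon C4.

Step 2
Reactants: 2 (S)-3-hydroxy-2,2-dimethylcyclopentan-1-one
Product: 3 (S)-3-[(tert-butyldimethylsilyl)oxy]-2,2-dimethylcyclopentan-1-one
Conditions: TBSCl, imidazole, DMF, rt
Reagents that add atoms: tert-butyldimethylsilyl chloride, CC(C)(C)[Si](C)(C)Cl
Why: Standard silylation protects the secondary alcohol for the organometallic steps and the Lewis-acid step.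

Step 3
Reactants: 3 (S)-3-[(tert-butyldimethylsilyl)oxy]-2,2-dimethylcyclopentan-1-one; 4 3-bromobut-3-en-1-ol
Product: 6 (1S,3S)-3-[(tert-butyldimethylsilyl)oxy]-1-(4-hydroxybut-1-en-2-yl)-2,2-dimethylcyclopentan-1-ol, via dilithio reagent 5 (not isolated)
Conditions: 4, t-BuLi (3.1 equiv), Et2O, −78 °C; then 3 premixed with LaCl3·2LiCl, THF, −78 → −20 °C; aq. NH4Cl
Reagents that add atoms: none
Why: Bromine–lithium exchange on the lithium alkoxide gives an alkenyllithium that should add 1,2 to the ketone from the face anti to the silyloxy group (substrate-controlled carbonyl addition, LaCl3·2LiCl suppressing enolization), so the new hydroxyl is cis to the silyloxy group.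

Step 4
Reactants: 6 (1S,3S)-3-[(tert-butyldimethylsilyl)oxy]-1-(4-hydroxybut-1-en-2-yl)-2,2-dimethylcyclopentan-1-ol
Product: 7 (1S,3S)-1-(4-bromobut-1-en-2-yl)-3-[(tert-butyldimethylsilyl)oxy]-2,2-dimethylcyclopentan-1-ol
Conditions: CBr4, PPh3, CH2Cl2, 0 °C
Reagents that add atoms: carbon tetrabromide, BrC(Br)(Br)Br
Why: Appel bromination should be selective for the primary alcohol because the tertiary allylic alcohol is too hindered to form an alkoxyphosphonium ion.

Step 5
Reactants: 7 (1S,3S)-1-(4-bromobut-1-en-2-yl)-3-[(tert-butyldimethylsilyl)oxy]-2,2-dimethylcyclopentan-1-ol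
Product: 8 (1S,3S)-1-(4-bromobut-1-en-2-yl)-3-[(tert-butyldimethylsilyl)oxy]-2,2-dimethyl-1-[(triethylsilyl)oxy]cyclopentane
Conditions: TESOTf, 2,6-lutidine, CH2Cl2, −78 → 0 °C
Reagents that add atoms: triethylsilyl trifluoromethanesulfonate, CC[Si](CC)(CC)OS(=O)(=O)C(F)(F)F
Why: Silyl triflate silylation caps the hindered tertiary alcohol, which permits Grignard formation in step 6 and provides the silyl ether that drives the pinacol shift in step 8.

Step 6
Reactants: 8 (1S,3S)-1-(4-bromobut-1-en-2-yl)-3-[(tert-butyldimethylsilyl)oxy]-2,2-dimethyl-1-[(triethylsilyl)oxy]cyclopentane; 9 prop-2-yn-1-ol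
Product: 13 (2Z)-2-(bromomethylidene)-5-{(1S,3S)-3-[(tert-butyldimethylsilyl)oxy]-2,2-dimethyl-1-[(triethylsilyl)oxy]cyclopentyl}hex-5-en-1-ol, via Grignard reagent 10 (not isolated), via bromomagnesium propargyl alkoxide 11 (not isolated), via alkenylmagnesium chelate 12 (not isolated)
Conditions: 8, Mg, THF, 40 °C; 9 + EtMgBr (1.0 equiv), THF, 0 °C; mix, CuI (10 mol%), −10 °C → rt; BrCCl2CCl2Br, −78 → 0 °C
Reagents that add atoms: 1,2-dibromo-1,1,2,2-tetrachloroethane, BrC(Cl)(Cl)C(Cl)(Cl)Br
Why: Copper-catalysed anti-carbomagnesiation of the propargyl alkoxide places the alkyl group on the internal carbon and magnesium on the terminal carbon cis to CH2O in a five-membered chelate, and stereoretentive bromination of that alkenylmagnesium should fix bromine cis to the hydroxymethyl group (Z).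

Step 7
Reactants: 13 (2Z)-2-(bromomethylidene)-5-{(1S,3S)-3-[(tert-butyldimethylsilyl)oxy]-2,2-dimethyl-1-[(triethylsilyl)oxy]cyclopentyl}hex-5-en-1-ol
Product: 14 (2Z)-2-(bromomethylidene)-5-{(1S,3S)-3-[(tert-butyldimethylsilyl)oxy]-2,2-dimethyl-1-[(triethylsilyl)oxy]cyclopentyl}hex-5-enal
Conditions: MnO2, CH2Cl2, rt
Reagents that add atoms: none
Why: Allylic oxidation with MnO2 is neutral and should leave the Z-bromoalkene and both silyl ethers untouched.

Step 8
Reactants: 14 (2Z)-2-(bromomethylidene)-5-{(1S,3S)-3-[(tert-butyldimethylsilyl)oxy]-2,2-dimethyl-1-[(triethylsilyl)oxy]cyclopentyl}hex-5-enal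
Product: 16 (4S,6R)-9-[(Z)-bromomethylidene]-4-[(tert-butyldimethylsilyl)oxy]-8-hydroxy-5,5-dimethylspiro[5.5]undecan-1-one, via tertiary carbocation 15 (not isolated)
Conditions: Me2AlCl (2.2 equiv), CH2Cl2, −78 → −30 °C; then 1 M aq. HCl, THF, 0 °C
Reagents that add atoms: none
Why: Proposed new method: Me2AlCl activates the enal, the CH2 terminus of the 1,1-disubstituted alkene attacks the aldehyde carbon (C7–C8), and the tertiary cation at C6 next to the silyloxy carbon is quenched by 1,2-shift of the antiperiplanar C1–C5 bond with loss of Et3Si+; the closest known reaction type is the Prins–pinacol ring-enlarging annulation of 1-alkenylcycloalkanol silyl ethers started by oxocarbenium ions, extended here to a Lewis-acid-bound β-bromoenal. Ring B closes by 6-endo-trig Prins attack through a chair, and ring A grows from five to six members by migration of the gem-dimethyl carbon C5 from C1 to C6. The spiro stereocenter is controlled by the carbinol stereocenter C1: C5 must lie anti to the incoming aldehyde, and of the two remaining substituents the small silyloxy oxygen should take the position beside the tether CH2 (C11) while the ring CH2 (C2) takes the less crowded position beside =CH2 (C7), which puts C11 cis and C7 trans to the C4 oxygen. The new carbinol C8 is uncontrolled and is removed in step 9. The step needs migration of quaternary C5 rather than C2, secured by the higher migratory aptitude of the more substituted carbon and by the strain of the rotamer that would put the CMe2 group in the alkene plane. It also needs 1,2- rather than 1,4-attack on the enal and an intact Z-bromoalkene, secured by the bromine-shielded β-carbon and a chloride-poor aluminium Lewis acid at low temperature.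

Step 9
Reactants: 16 (4S,6R)-9-[(Z)-bromomethylidene]-4-[(tert-butyldimethylsilyl)oxy]-8-hydroxy-5,5-dimethylspiro[5.5]undecan-1-one
Product: 17 (4S,6R)-9-[(Z)-bromomethylidene]-4-[(tert-butyldimethylsilyl)oxy]-5,5-dimethylspiro[5.5]undec-7-en-1-one
Conditions: Martin sulfurane Ph2S[OC(CF3)2Ph]2, CH2Cl2, 0 °C → rt
Reagents that add atoms: none
Why: Sulfurane dehydration of the secondary allylic alcohol can only remove a hydrogen from C7 (C9 carries none), so either C8 epimer should give the conjugated C7=C8/C9=C12 bromodiene.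

Step 10
Reactants: 17 (4S,6R)-9-[(Z)-bromomethylidene]-4-[(tert-butyldimethylsilyl)oxy]-5,5-dimethylspiro[5.5]undec-7-en-1-one
Product: 18 tert-butyl{[(4S,6S)-9-[(Z)-bromomethylidene]-5,5-dimethyl-1-methylidenespiro[5.5]undec-7-en-4-yl]oxy}dimethylsilane
Conditions: Cp2TiMe2 (3 equiv), toluene, 75 °C, dark
Reagents that add atoms: dimethyltitanocene Cp2TiMe2, C[Ti+2]C.c1cc[cH-]c1.c1cc[cH-]c1
Why: Petasis methylenation (thermally generated Cp2Ti=CH2) is a non-basic carbonyl olefination suited to hindered, enolizable ketones and should tolerate the alkenyl bromide and the silyl ether.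

Step 11
Reactants: 18 tert-butyl{[(4S,6S)-9-[(Z)-bromomethylidene]-5,5-dimethyl-1-methylidenespiro[5.5]undec-7-en-4-yl]oxy}dimethylsilane
Product: 19 (4S,6S)-9-[(Z)-bromomethylidene]-5,5-dimethyl-1-methylidenespiro[5.5]undec-7-en-4-ol
Conditions: TBAF, THF, rt → 45 °C
Reagents that add atoms: none
Why: Fluoride-mediated desilylation frees the secondary alcohol without touching the triene or the alkenyl bromide.

Step 12
Reactants: 19 (4S,6S)-9-[(Z)-bromomethylidene]-5,5-dimethyl-1-methylidenespiro[5.5]undec-7-en-4-ol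
Product: 20 (4R,6S)-4-bromo-9-[(Z)-bromomethylidene]-5,5-dimethyl-1-methylidenespiro[5.5]undec-7-ene
Conditions: CBr4, P(n-C8H17)3, 2,6-di-tert-butylpyridine, toluene, 60 °C
Reagents that add atoms: carbon tetrabromide, BrC(Br)(Br)Br
Why: Appel-type bromination displaces the alkoxyphosphonium group by bromide in an SN2 reaction with inversion, which should turn the (4S)-carbinol into the (4R)-bromide cis to the C7 arm, while the hindered base scavenges HBr.

**Compound list**

1 | 2,2-dimethylcyclopentane-1,3-dione | CC1(C)C(=O)CCC1=O | starting material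
2 | (S)-3-hydroxy-2,2-dimethylcyclopentan-1-one | O=C1CC[C@H](O)C1(C)C | intermediate
3 | (S)-3-[(tert-butyldimethylsilyl)oxy]-2,2-dimethylcyclopentan-1-one | O=C1CC[C@H](O[Si](C)(C)C(C)(C)C)C1(C)C | intermediate
4 | 3-bromobut-3-en-1-ol | C=C(Br)CCO | starting material
5 | lithium 3-lithiobut-3-en-1-olate (not isolated) | [Li]C(=C)CCO[Li] | intermediate
6 | (1S,3S)-3-[(tert-butyldimethylsilyl)oxy]-1-(4-hydroxybut-1-en-2-yl)-2,2-dimethylcyclopentan-1-ol (OH cis to OTBS) | O[C@]1(C(=C)CCO)CC[C@H](O[Si](C)(C)C(C)(C)C)C1(C)C | intermediate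
7 | (1S,3S)-1-(4-bromobut-1-en-2-yl)-3-[(tert-butyldimethylsilyl)oxy]-2,2-dimethylcyclopentan-1-ol | O[C@]1(C(=C)CCBr)CC[C@H](O[Si](C)(C)C(C)(C)C)C1(C)C | intermediate
8 | (1S,3S)-1-(4-bromobut-1-en-2-yl)-3-[(tert-butyldimethylsilyl)oxy]-2,2-dimethyl-1-[(triethylsilyl)oxy]cyclopentane | CC[Si](CC)(CC)O[C@]1(C(=C)CCBr)CC[C@H](O[Si](C)(C)C(C)(C)C)C1(C)C | intermediate
9 | prop-2-yn-1-ol | C#CCO | starting material
10 | Grignard reagent of 8 (not isolated) | CC[Si](CC)(CC)O[C@]1(C(=C)CC[Mg]Br)CC[C@H](O[Si](C)(C)C(C)(C)C)C1(C)C | intermediate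
11 | bromomagnesium prop-2-yn-1-olate (not isolated) | C#CCO[Mg]Br | intermediate
12 | alkenylmagnesium chelate, a 4-substituted 2,5-dihydro-1,2-oxamagnesole (not isolated) | CC[Si](CC)(CC)O[C@]1(C(=C)CCC2=C[Mg]OC2)CC[C@H](O[Si](C)(C)C(C)(C)C)C1(C)C | intermediate
13 | (2Z)-2-(bromomethylidene)-5-{(1S,3S)-3-[(tert-butyldimethylsilyl)oxy]-2,2-dimethyl-1-[(triethylsilyl)oxy]cyclopentyl}hex-5-en-1-ol (Br cis to CH2OH) | CC[Si](CC)(CC)O[C@]1(C(=C)CC/C(CO)=C/Br)CC[C@H](O[Si](C)(C)C(C)(C)C)C1(C)C | intermediate
14 | (2Z)-2-(bromomethylidene)-5-{(1S,3S)-3-[(tert-butyldimethylsilyl)oxy]-2,2-dimethyl-1-[(triethylsilyl)oxy]cyclopentyl}hex-5-enal | CC[Si](CC)(CC)O[C@]1(C(=C)CC/C(C=O)=C/Br)CC[C@H](O[Si](C)(C)C(C)(C)C)C1(C)C | intermediate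
15 | tertiary cyclohexyl cation at C6 with aluminium-bound C8 alkoxide, Prins intermediate (not isolated; C8 undefined) | CC[Si](CC)(CC)O[C@]1([C+]2CC/C(=C/Br)C(O[Al-](C)(C)Cl)C2)CC[C@H](O[Si](C)(C)C(C)(C)C)C1(C)C | intermediate
16 | (4S,6R)-9-[(Z)-bromomethylidene]-4-[(tert-butyldimethylsilyl)oxy]-8-hydroxy-5,5-dimethylspiro[5.5]undecan-1-one (C8 epimers) | O=C1CC[C@H](O[Si](C)(C)C(C)(C)C)C(C)(C)[C@@]12CC(O)/C(=C\Br)CC2 | intermediate
17 | (4S,6R)-9-[(Z)-bromomethylidene]-4-[(tert-butyldimethylsilyl)oxy]-5,5-dimethylspiro[5.5]undec-7-en-1-one | O=C1CC[C@H](O[Si](C)(C)C(C)(C)C)C(C)(C)[C@@]12C=C/C(=C\Br)CC2 | intermediate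
18 | tert-butyl{[(4S,6S)-9-[(Z)-bromomethylidene]-5,5-dimethyl-1-methylidenespiro[5.5]undec-7-en-4-yl]oxy}dimethylsilane | C=C1CC[C@H](O[Si](C)(C)C(C)(C)C)C(C)(C)[C@@]12C=C/C(=C\Br)CC2 | intermediate
19 | (4S,6S)-9-[(Z)-bromomethylidene]-5,5-dimethyl-1-methylidenespiro[5.5]undec-7-en-4-ol (OH trans to the C7 arm) | C=C1CC[C@H](O)C(C)(C)[C@@]12C=C/C(=C\Br)CC2 | intermediate
20 | (4R,6S)-4-bromo-9-[(Z)-bromomethylidene]-5,5-dimethyl-1-methylidenespiro[5.5]undec-7-ene (CNP0142773.1; Br cis to the C7 arm, vinylic Br cis to C8) | C=C1CC[C@@H](Br)C(C)(C)[C@@]12C=C/C(=C\Br)CC2 | target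

**Step count and risks**

Total step count: 12. Longest linear sequence: 12 steps (1 → 20).

Steps most likely to fail:

1. Step 8 (proposed new method). Possible failures:
   - loss of facial control in the 1,2-shift, if the silyloxy group and C2 exchange their in-plane positions, which gives the spiro epimer;
   - conjugate attack of the alkene on the bromoenal;
   - proton loss from the C6 cation instead of migration;
   - Z→E isomerization of the bromoenal by reversible halide addition.

   Fallback with known, stereospecific chemistry, setting out from 13 and returning at 17. Appel bromination (CBr4, PPh3) should give the allylic bromide F1. Copper-catalysed SN2 coupling with CH2=CHMgBr (CuI cat., THF, −30 °C) should give the skipped triene F2. Ring-closing metathesis with the second-generation Hoveyda–Grubbs catalyst RuCl2(H2IMes)(=CH-C6H4-2-OiPr) should close ring B as the cyclohexene F3. Shi epoxidation (KHSO5, K2CO3 buffer) with the enantiomer of the D-fructose-derived ketone, chosen by analogy with 1-phenylcyclohexene, should give the epoxide F4 by reagent control. BF3·OEt2 should then trigger the semipinacol rearrangement of the epoxy silyl ether, C5 migrating anti to the epoxide C–O bond, to the β-hydroxy ketone F5. Martin sulfurane dehydration of F5 gives 17.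

2. Step 12. Possible failures: E2 elimination toward C3, slow backside attack beside the quaternary C5, and methyl shift after ionization. Fallback setting out from 19 and returning at 20: activation and displacement are separated. Tf2O and pyridine in CH2Cl2 at −30 °C should give the isolable triflate F6, which is displaced with inversion by Bu4NBr in toluene at 0 °C → rt, without phosphorus reagents or heating.

3. Step 10. Possible failures: no olefination for steric reasons at the ketone flanked by the spiro carbon, or enolization by the titanium reagent. Fallback setting out from 17 and returning at 18: Peterson olefination. Me3SiCH2Li with CeCl3 in THF at −78 °C should add to give the β-hydroxysilane F7, and KH in THF then eliminates to 18.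

Further compounds
F1 | step 8 | (1S,3S)-1-[(5Z)-6-bromo-5-(bromomethyl)hexa-1,5-dien-2-yl]-3-[(tert-butyldimethylsilyl)oxy]-2,2-dimethyl-1-[(triethylsilyl)oxy]cyclopentane | CC[Si](CC)(CC)O[C@]1(C(=C)CC/C(CBr)=C/Br)CC[C@H](O[Si](C)(C)C(C)(C)C)C1(C)C
F2 | step 8 | (1S,3S)-1-[(5Z)-5-(bromomethylidene)octa-1,7-dien-2-yl]-3-[(tert-butyldimethylsilyl)oxy]-2,2-dimethyl-1-[(triethylsilyl)oxy]cyclopentane | CC[Si](CC)(CC)O[C@]1(C(=C)CC/C(CC=C)=C/Br)CC[C@H](O[Si](C)(C)C(C)(C)C)C1(C)C
F3 | step 8 | (1S,3S)-1-[(4Z)-4-(bromomethylidene)cyclohex-1-en-1-yl]-3-[(tert-butyldimethylsilyl)oxy]-2,2-dimethyl-1-[(triethylsilyl)oxy]cyclopentane | CC[Si](CC)(CC)O[C@]1(C2=CC/C(=C\Br)CC2)CC[C@H](O[Si](C)(C)C(C)(C)C)C1(C)C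
F4 | step 8 | 1,2-epoxide of F3 with oxygen on the alkene face opposite to the later migration of C5 | CC[Si](CC)(CC)O[C@]1([C@@]23CC/C(=C/Br)C[C@@H]2O3)CC[C@H](O[Si](C)(C)C(C)(C)C)C1(C)C
F5 | step 8 | (4S,6S,7S)-9-[(Z)-bromomethylidene]-4-[(tert-butyldimethylsilyl)oxy]-7-hydroxy-5,5-dimethylspiro[5.5]undecan-1-one | O=C1CC[C@H](O[Si](C)(C)C(C)(C)C)C(C)(C)[C@@]12[C@@H](O)C/C(=C\Br)CC2
F6 | step 12 | (4S,6S)-9-[(Z)-bromomethylidene]-5,5-dimethyl-1-methylidenespiro[5.5]undec-7-en-4-yl trifluoromethanesulfonate | C=C1CC[C@H](OS(=O)(=O)C(F)(F)F)C(C)(C)[C@@]12C=C/C(=C\Br)CC2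
F7 | step 10 | (4S,6R)-9-[(Z)-bromomethylidene]-4-[(tert-butyldimethylsilyl)oxy]-5,5-dimethyl-1-[(trimethylsilyl)methyl]spiro[5.5]undec-7-en-1-ol (C1 epimers) | C[Si](C)(C)CC1(O)CC[C@H](O[Si](C)(C)C(C)(C)C)C(C)(C)[C@@]12C=C/C(=C\Br)CC2
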